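## Retrosynthetic overview

1. The senecioate on O9 is removed first (acylation). The O7 isovalerate and the C9 carbinol are then taken back together to a 7-hydroxy-9-ketone (Evans–Tishchenko reduction), whose C7 oxygen comes from conjugate borylation of a C7=C8–C9=O enone.
2. That enone goes back through the 1,9-dione to a single C–H hydroxylation at C9 of longipin-2-en-1-one, which is the C1 allylic oxidation product of α-longipinene.
3. Feature on which the plan rests: the fifteen skeletal carbons are one unbroken head-to-tail farnesyl chain, C5–C4–C3(Me)–C2–C1–C11–C10(Me)–C9–C8–C7–C6(Me)2. The tricycle differs from it only by the bonds C5–C6, C5–C11 and C4–C10, which are cut in one disconnection to (2E,6E)-farnesyl diphosphate.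
4. Ring order in the forward sense: C5–C6 closes the eleven-membered humulyl ring, transannular C5–C11 divides it into the six- and seven-membered rings, and C4–C10 closes the cyclobutane. C4, C5, C10 and C11 are all set there.
5. The diphosphate is made from (2E,6E)-farnesol in two steps.

Key step: step 3

Numbering used throughout: C1 carbonyl, C2=C3 with methyl on C3, cyclobutane C4–C5–C11–C10, gem-dimethyl C6, then C7, C8, C9, and methyl on C10.

Assumption: a class 1 α-longipinene synthase giving the (4R,5R,10S,11R) hydrocarbon (1R,2S,7R,8R in tricyclo[5.4.0.0^2,8]undecane numbering) is available by choice among natural synthases or by engineering. The cage keeps this geometry throughout; its descriptors change to 4R,5S,10R,11R only through priority changes once oxygen is added.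

## Route

Step 1
Reactants: 1 (2E,6E)-farnesol
Product: 2 (2E,6E)-farnesyl chloride
Conditions: NCS, Me2S, CH2Cl2, −40 → 0 °C
Reagents that add atoms: N-chlorosuccinimide, O=C1CCC(=O)N1Cl
Why: Corey–Kim chlorination, in which the alcohol is activated as an alkoxysulfonium ion and displaced by chloride at the primary carbon under cold, neutral conditions, so that neither allylic transposition nor 2E/2Z isomerisation should occur.

Step 2
Reactants: 2 (2E,6E)-farnesyl chloride
Product: 3 (2E,6E)-farnesyl diphosphate (drawn as the free acid, handled as the trisammonium salt)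
Conditions: (Bu4N)3HP2O7 (2 equiv), MeCN, rt; then cation exchange (sulfonated polystyrene resin, NH4+ form, aq. NH4HCO3/iPrOH), cellulose chromatography
Reagents that add atoms: tris(tetrabutylammonium) hydrogen diphosphate, CCCC[N+](CCCC)(CCCC)CCCC.CCCC[N+](CCCC)(CCCC)CCCC.CCCC[N+](CCCC)(CCCC)CCCC.OP(=O)([O-])OP(=O)([O-])[O-]
Why: SN2 displacement of a primary allylic chloride by the acetonitrile-soluble diphosphate anion, which attacks the CH2 terminus directly and so keeps the 2E geometry that the cyclase recognises.

Step 3
Reactants: 3 (2E,6E)-farnesyl diphosphate
Product: 4 α-longipinene, (4R,5R,10S,11R)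
Conditions: recombinant α-longipinene synthase (class 1 sesquiterpene synthase, expressed in E. coli), MgCl2 (10 mM), HEPES buffer pH 7.5, dithiothreitol, 30 °C, pentane overlay
Reagents that add atoms: none
Why: This is a class 1 terpene synthase cyclisation of the native substrate, a known reaction type: the magnesium cluster ionises the diphosphate, the allyl cation passes through the nerolidyl ion pair so that the C3=C4 bond becomes cisoid, and C5 adds to C6 of the distal alkene in an anti-Markovnikov 11-endo closure that gives the humulyl cation with the charge on C7. A 1,3-hydride shift from C5 to C7 creates the C5–C4–C3 allyl cation, whose C5 end is attacked across the ring by C11 of the C10=C11 alkene (6-exo for the cyclohexene, 7-endo for the cycloheptane), which divides the eleven-membered ring into the six- and seven-membered rings of the himachalyl cation with the charge on C10. The C3=C4 alkene then adds through C4 to C10 in a 4-exo, pinene-type closure that forms the cyclobutane and a tertiary C3 cation, and loss of a C2 proton leaves the C2=C3 alkene. The relative configuration of C4, C5, C10 and C11 is dictated by the cage, because the C5–C6 and C10–C9 bonds must both point away from the C1–C3 bridge to span the seven-membered ring, and the absolute configuration is set by the fold in which the active site holds the chain. The step needs product selectivity over early proton loss (humulene, himachalenes) and over further rearrangement of the longipinyl cation (longifolene, longicyclene), and it needs the right enantiomer; both are secured by using a dedicated α-longipinene synthase whose closed hydrophobic pocket shields the cations and places the base at C2.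

Step 4
Reactants: 4 α-longipinene
Product: 5 (4R,5S,10R,11R)-longipin-2-en-1-one
Conditions: CrO3, 3,5-dimethylpyrazole, CH2Cl2, −20 °C
Reagents that add atoms: chromium trioxide, O=[Cr](=O)=O
Why: Allylic oxidation by the chromium trioxide–3,5-dimethylpyrazole complex, in which the ring methylene C1 is the only allylic position that can become a conjugated ketone (C4 is a cyclobutane bridgehead), as in the conversion of α-pinene into verbenone, and no stereocentre is touched.

Step 5
Reactants: 5 (4R,5S,10R,11R)-longipin-2-en-1-one
Product: 6 (4R,5S,9R,10R,11R)-9-hydroxylongipin-2-en-1-one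
Conditions: engineered cytochrome P450 BM3 variant (selected from a mutant library on 5 for oxidation at C9), NADP+ (cat.), glucose, glucose dehydrogenase, air, potassium phosphate buffer pH 8.0, 2% DMSO, 25 °C
Reagents that add atoms: dioxygen, O=O
Why: Proposed new method: no hydroxylase is known for C9 of this skeleton, so the step rests on directed evolution; the ferryl-oxo porphyrin radical cation of the haem should abstract a hydrogen atom from C9 and the carbon radical should recombine with the iron-bound hydroxyl (rebound), the enone having already deactivated C11, C4 and the C3 methyl toward this electrophilic oxidant so that only the ring methylenes C7, C8 and C9 compete and the evolved pocket has to choose C9, while the face of attack is immaterial because C9 becomes a carbonyl in step 6 (the 9R alcohol is drawn); the closest known reaction type is hydroxylation of unactivated ring methylenes of terpenoids by engineered P450 BM3 variants.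

Step 6
Reactants: 6 (4R,5S,9R,10R,11R)-9-hydroxylongipin-2-en-1-one
Product: 7 (4R,5S,10R,11R)-longipin-2-ene-1,9-dione
Conditions: Dess–Martin periodinane, NaHCO3, CH2Cl2, rt
Reagents that add atoms: none
Why: Dess–Martin oxidation of a secondary alcohol to the ketone under buffered, non-enolising conditions, to which the enone and the cage are inert and in which the C9 stereocentre is erased on purpose.

Step 7
Reactants: 7 (4R,5S,10R,11R)-longipin-2-ene-1,9-dione
Product: 8 (4R,5S,10R,11R)-longipina-2,7-diene-1,9-dione
Conditions: IBX (3 equiv), DMSO/fluorobenzene, 70 °C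
Reagents that add atoms: none
Why: IBX dehydrogenation of a ketone through its enol, where the C9 ketone can enolise only toward C8 because C10 is quaternary and the new alkene must stop at C7=C8 because C6 is quaternary, while the C1 enone offers no position from which a further ring alkene could form.

Step 8
Reactants: 8 (4R,5S,10R,11R)-longipina-2,7-diene-1,9-dione
Product: 10 (4R,5S,7R,10R,11R)-7-hydroxylongipin-2-ene-1,9-dione, via C7 pinacolboronate 9 (not isolated)
Conditions: B2pin2 (1.2 equiv), CuCl (5 mol %), NaOtBu (10 mol %), QuinoxP* (6 mol %, antipode as stated under Why), MeOH (2 equiv), THF, 0 °C → rt; then NaBO3·4H2O, THF/H2O, rt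
Reagents that add atoms: bis(pinacolato)diboron, CC1(C)OB(OC1(C)C)B1OC(C)(C)C(C)(C)O1; sodium perborate tetrahydrate, [Na+].[O-]OB=O.O.O.O.O
Why: Copper-catalysed asymmetric conjugate borylation followed by stereoretentive C–B oxidation, in which the copper–boryl species should add to the β-monosubstituted C7=C8–C9=O enone and not to the β,β-disubstituted C2=C3–C1=O enone; because the two faces at C7 differ only through the remote C1 carbonyl versus C3 methyl (the cage around the seven-membered ring is otherwise mirror-symmetric), the C7 configuration is set by the ligand, whose antipode is chosen by trial on 8 to deliver boron to the face turned toward C4, and perborate then replaces boron by hydroxyl with retention.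

Step 9
Reactants: 10 (4R,5S,7R,10R,11R)-7-hydroxylongipin-2-ene-1,9-dione; 11 3-methylbutanal
Product: 12 (4R,5S,7R,9R,10R,11R)-9-hydroxy-1-oxolongipin-2-en-7-yl 3-methylbutanoate
Conditions: 11 (6 equiv), SmI2 (0.3 equiv, added to the aldehyde before the substrate), THF, −10 °C
Reagents that add atoms: none
Why: Evans–Tishchenko reduction, in which the C7 hydroxyl and the aldehyde form a samarium-bound hemiacetal whose hydride is passed through a six-membered transition state to the C9 carbonyl on the ring face that carries the C7 oxygen, so that the new C9 hydroxyl ends trans (1,3-anti) to O7 and the isovalerate is created on O7 in the same event, while the C1 enone, having no neighbouring hydroxyl, is left alone.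

Step 10
Reactants: 12 (4R,5S,7R,9R,10R,11R)-9-hydroxy-1-oxolongipin-2-en-7-yl 3-methylbutanoate; 13 3-methylbut-2-enoyl chloride
Product: 14 (4R,5S,7R,9R,10R,11R)-7-(3-methylbutanoyloxy)-1-oxolongipin-2-en-9-yl 3-methylbut-2-enoate (CNP0335239.1)
Conditions: 13 (2 equiv), pyridine, DMAP (0.1 equiv), CH2Cl2, 0 °C → rt
Reagents that add atoms: none
Why: Acylation of a secondary alcohol by an acid chloride through the N-acylpyridinium ion, with pyridine as the only stoichiometric base so that the senecioyl unit is not deconjugated through its vinylketene, with the trans-disposed O7 ester unable to migrate across the ring, and with no stereocentre touched.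

## Compound list

1 | (2E,6E)-farnesol | CC(C)=CCC/C(C)=C/CC/C(C)=C/CO | starting material
2 | (2E,6E)-farnesyl chloride | CC(C)=CCC/C(C)=C/CC/C(C)=C/CCl | intermediate
3 | (2E,6E)-farnesyl diphosphate (free acid drawn; used as trisammonium salt) | CC(C)=CCC/C(C)=C/CC/C(C)=C/COP(=O)(O)OP(=O)(O)O | intermediate
4 | α-longipinene, (4R,5R,10S,11R) | C1CCC(C)(C)[C@@H]2[C@H]3CC=C(C)[C@@H]2[C@]31C | intermediate
5 | (4R,5S,10R,11R)-longipin-2-en-1-one | C1CCC(C)(C)[C@@H]2[C@H]3C(=O)C=C(C)[C@@H]2[C@]31C | intermediate
6 | (4R,5S,9R,10R,11R)-9-hydroxylongipin-2-en-1-one | O[C@@H]1CCC(C)(C)[C@@H]2[C@H]3C(=O)C=C(C)[C@@H]2[C@]31C | intermediate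
7 | (4R,5S,10R,11R)-longipin-2-ene-1,9-dione | O=C1CCC(C)(C)[C@@H]2[C@H]3C(=O)C=C(C)[C@@H]2[C@]31C | intermediate
8 | (4R,5S,10R,11R)-longipina-2,7-diene-1,9-dione | O=C1C=CC(C)(C)[C@@H]2[C@H]3C(=O)C=C(C)[C@@H]2[C@]31C | intermediate
9 | (4R,5S,7R,10R,11R)-7-(4,4,5,5-tetramethyl-1,3,2-dioxaborolan-2-yl)longipin-2-ene-1,9-dione (boron on the ring face toward C4; not isolated) | O=C1C[C@@H](B2OC(C)(C)C(C)(C)O2)C(C)(C)[C@@H]2[C@H]3C(=O)C=C(C)[C@@H]2[C@]31C | intermediate
10 | (4R,5S,7R,10R,11R)-7-hydroxylongipin-2-ene-1,9-dione | O=C1C[C@@H](O)C(C)(C)[C@@H]2[C@H]3C(=O)C=C(C)[C@@H]2[C@]31C | intermediate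
11 | 3-methylbutanal | CC(C)CC=O | starting material
12 | (4R,5S,7R,9R,10R,11R)-9-hydroxy-1-oxolongipin-2-en-7-yl 3-methylbutanoate | O[C@@H]1C[C@@H](OC(=O)CC(C)C)C(C)(C)[C@@H]2[C@H]3C(=O)C=C(C)[C@@H]2[C@]31C | intermediate
13 | 3-methylbut-2-enoyl chloride | CC(C)=CC(Cl)=O | starting material
14 | (4R,5S,7R,9R,10R,11R)-7-(3-methylbutanoyloxy)-1-oxolongipin-2-en-9-yl 3-methylbut-2-enoate | CC(C)=CC(=O)O[C@@H]1C[C@@H](OC(=O)CC(C)C)C(C)(C)[C@@H]2[C@H]3C(=O)C=C(C)[C@@H]2[C@]31C | target

Total step count: 10. Longest linear sequence: 10 steps (1 to 14).

## Steps most likely to fail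

**1. Step 5 (the step that carries the label).** Oxygen may be inserted at the wrong ring methylene (C8 is the least hindered), a methyl group may be hydroxylated, or no variant of the library may bind the hydrophobic ketone productively.

Fallback, known chemistry, from 5 back to 8. It uses the innate preference of intermolecular hydrogen-atom abstraction for C8, the only ring methylene not flanked by a quaternary carbon. Visible-light C–H bromination of 5 with N-bromo-N-tert-butyl-3,5-bis(trifluoromethyl)benzamide in benzene at rt should give 8-bromolongipin-2-en-1-one F1 (C8 epimers). Dehydrobromination with DBU in toluene at 90 °C should give longipina-2,7-dien-1-one F2, accompanied by its double-bond isomer longipina-2,8-dien-1-one F3. Allylic oxidation of the mixture with tert-butyl hydroperoxide and Rh2(cap)4 (dirhodium tetracaprolactamate), K2CO3, CH2Cl2, rt, runs through the C7–C8–C9 allyl radical that both alkenes share. Oxygenation at its less encumbered end C9 (C7 is crowded by the geminal methyls on C6) should give dienedione 8, and the route continues at step 8.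

**2. Step 8.** The copper–boryl species may fail to add at a neopentyl β-carbon, may add to the wrong face because the ligand has to impose selectivity on a substrate with almost no facial bias, or the β-hydroxy ketone may eliminate back to the enone during the oxidative work-up.

Fallback from 8 back to 10. The oxygen is brought in as a nucleophile and unmasked reductively. Weitz–Scheffer epoxidation of 8 (tert-butyl hydroperoxide, DBU, CH2Cl2, 0 °C) should attack only the β-monosubstituted enone. It should give 7,8-epoxylongipin-2-ene-1,9-dione with the oxirane oxygen on the ring face toward C4, F4, together with its face isomer, the 7,8-epoxide with the oxirane oxygen on the face toward C11, F5; the two are separated on silica. Treating F4 with sodium phenylselenide (from (PhSe)2 and NaBH4 in EtOH, AcOH, 0 °C) cleaves the C8–O bond of the α,β-epoxy ketone and leaves the C7–O bond untouched, which should give hydroxy dione 10.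

**3. Step 9.** Electron transfer from residual SmI2 to the C9 ketone may open the adjacent strained C10–C11 bond (the two carbonyls form a 1,4-diketone across a cyclobutane bond). The β-hydroxy ketone may also undergo retro-aldol ring opening or dehydration under Lewis acid, and hydride transfer to a ketone flanked by a quaternary carbon may be slow.

Fallback from 10 to 14. The reduction and the two acylations are separated. Evans–Saksena reduction of 10 (Me4NBH(OAc)3, MeCN/AcOH, −30 °C), with hydride delivered from boron bound to O7, should give the trans diol (4R,5S,7R,9R,10R,11R)-7,9-dihydroxylongipin-2-en-1-one F6. The C9 hydroxyl is less hindered than the C7 hydroxyl, which sits next to the geminal methyls. Acylating it with 13 (1.1 equiv, pyridine, CH2Cl2, −10 °C) should give (4R,5S,7R,9R,10R,11R)-7-hydroxy-1-oxolongipin-2-en-9-yl 3-methylbut-2-enoate F7. 3-Methylbutanoyl chloride, DMAP and pyridine in CH2Cl2 at rt then esterify O7 to give 14.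

## Further compounds

F1 | step 5 | 8-bromolongipin-2-en-1-one (C8 epimers, cage as in 5) | C1C(Br)CC(C)(C)[C@@H]2[C@H]3C(=O)C=C(C)[C@@H]2[C@]31C
F2 | step 5 | (4R,5S,10R,11R)-longipina-2,7-dien-1-one | C1C=CC(C)(C)[C@@H]2[C@H]3C(=O)C=C(C)[C@@H]2[C@]31C
F3 | step 5 | longipina-2,8-dien-1-one (cage as in 5) | C1=CCC(C)(C)[C@@H]2[C@H]3C(=O)C=C(C)[C@@H]2[C@]31C
F4 | step 8 | 7,8-epoxylongipin-2-ene-1,9-dione, oxirane oxygen on the ring face toward C4 | O=C1[C@H]4O[C@H]4C(C)(C)[C@@H]2[C@H]3C(=O)C=C(C)[C@@H]2[C@]31C
F5 | step 8 | 7,8-epoxylongipin-2-ene-1,9-dione, oxirane oxygen on the ring face toward C11 | O=C1[C@@H]4O[C@@H]4C(C)(C)[C@@H]2[C@H]3C(=O)C=C(C)[C@@H]2[C@]31C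
F6 | step 9 | (4R,5S,7R,9R,10R,11R)-7,9-dihydroxylongipin-2-en-1-one | O[C@@H]1C[C@@H](O)C(C)(C)[C@@H]2[C@H]3C(=O)C=C(C)[C@@H]2[C@]31C
F7 | step 9 | (4R,5S,7R,9R,10R,11R)-7-hydroxy-1-oxolongipin-2-en-9-yl 3-methylbut-2-enoate | CC(C)=CC(=O)O[C@@H]1C[C@@H](O)C(C)(C)[C@@H]2[C@H]3C(=O)C=C(C)[C@@H]2[C@]31C
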